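The readings come from a simulation for substances that don't exist.

Early in a run the target looks very clean, so I start from the first readings of these closed flasks.

| setting | north-east | south-west | west | noon | midnight |
|---|---|---|---|---|---|
| substrate | 0.20 M | 0.10 M | 0.15 M | 0.20 M | 0.20 M |
| remark | run made earlier | run made earlier | run made earlier | a single well-mixed tank run continuously and read at steady state, 6.0 h in it on average | a closed flask charged with all of it at once and left for 6.0 h |
| time |  |  |  |  | 6.0 h |

| run | time / h | target / % | side product / % | substrate / % |
|---|---|---|---|---|
| north-east | 0.500 | 25.9 | 1.3 | 6.8 |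
| north-east | 0.833 | 44.3 | 0.8 | 2.3 |
| north-east | 1.50 | 69.7 | 4.2 | 0 |
| north-east | 3.00 | 86.8 | 7.0 | 0.6 |
| north-east | 6.00 | 86.3 | 10.4 | 0.3 |
| south-west | 1.00 | 53.9 | 2.9 | 2.2 |
| south-west | 2.00 | 77.4 | 4.4 | 0.8 |
| south-west | 3.00 | 83.8 | 6.7 | 0 |
| south-west | 4.00 | 87.0 | 6.9 | 2.0 |
| south-west | 5.00 | 87.2 | 8.0 | 1.0 |
| west | 0.417 | 22.6 | 0 | 11.8 |
| west | 0.667 | 35.1 | 0.8 | 1.8 |
| west | 1.33 | 65.4 | 2.6 | 0.3 |
| west | 2.50 | 81.0 | 5.5 | 0.4 |
| west | 5.00 | 89.0 | 8.2 | 0.3 |

(scatter of a reading: 1 percentage point)

- the stated concentrations are those of everything mixed, before any reaction; amounts are the same in each set-up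
- candidate steps: substrate <-> intermediate A; intermediate A -> intermediate B; intermediate C -> target; intermediate B -> side product; intermediate A -> intermediate C
- the earlier runs were made in a closed, stirred flask

* the set-up with the highest share of target in all that became target or side product, at the outlet or at the end ("none" if the first two lie within 2 percentage points) (noon / midnight / none)
* share of target in all that became target or side product, at the outlet or at the end, noon
* share of target in all that became target or side product, at the outlet or at the end, midnight

In the south-west run at 1.00 h, target reads 53.9% and side product 2.9%, a share of target of 94.9%. Yet the last target readings of the three runs average P = 87.5% of the charge, and those two numbers seem to disagree.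

I reckon with the fraction left, not the fraction made. Intermediate A branches towards intermediate C and target, and towards intermediate B and side product. I take the rest of the charge, S = 12.5%, to enter the side branch. In the north-east run at 3.00 h, side product reads 7.0%, so by that scattered reading a fraction 44.0% of S still waits. Let L = exp(−k_B t) be the fraction of the side branch not yet side product at time t, with k_B its first-order rate constant; this reading puts k_B at 0.274 h⁻¹. The south-west reading at 1.00 h likewise puts the first-order constant k_C of the target branch at 0.957 h⁻¹, faster than k_B, so the early share runs high and sinks towards P. After target goes flat, side product is the reading to watch.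

For the midnight flask I reckon L = 19.4%, giving a share of 89.7%. In the noon tank I take the fraction left of a first-order step of constant k as one over one plus kτ, with τ the mean time of 6.0 h: 37.9% for the side branch and 14.8% for the target branch. That gives 90.6%, a gap of 0.90 percentage points, below the margin.

The forecast stands a little above my shares, at 91.2% for noon and 90.3% for midnight, and also answers none: “The tank holds back slightly more side product in B”.

The simulation gives 90.5% for noon and 89.4% for midnight, so the answer is none.

    substrate ⇌ intermediate A (K = 0.630, k = 0.0150 s⁻¹)
    intermediate A → intermediate B (k = 4.50 × 10⁻⁴ s⁻¹)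
    intermediate C → target (k = 3.60 × 10⁻⁴ s⁻¹)
    intermediate B → side product (k = 6.90 × 10⁻⁵ s⁻¹)
    intermediate A → intermediate C (k = 0.00290 s⁻¹)

By its path to side product, intermediate B has a half-life of 2.8 h, longer than the 0.53 h of intermediate C on its path to target, and with the k_B read above, L in the midnight flask at 6.0 h is 19.4%. Left for 60.0 h, that flask has hardly any L, my share falls to P = 87.5%, and the share the flask gives there is 86.6%.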